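**Strategy.** The upper 3-deoxyflavan unit is cut where its pyran ring C meets ring A: the ether oxygen O1 and the benzylic carbon C4 sit on the adjacent ring A carbons C8a and C4a, an ortho O,C pattern that an aryne accepts in one operation. The precursors are an open-chain (S)-3-aryl-3-silyloxypropanamide and a silylaryl triflate. Fluoride releases an alkoxide and a 3-bromoaryne; the alkoxide adds to the aryne (O1–C8a) and the resulting aryl anion closes onto the amide carbonyl (C4a–C4), giving the (2S)-flavanone with C2 untouched. The bromine steers the regiochemistry and leaves in the final hydrogenolysis. Reduction, then Lewis-acid coupling with benzylated (−)-epigallocatechin, forges the 4→8 bond.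

Key step: step 6

Remark: 6 and 16 are taken as purchasable; flavan-4-ol 15 is drawn as its expected major 2,4-cis epimer, its C4 configuration being erased by ionisation in step 9.

**Step 1**
Reactants: 1 4-(benzyloxy)phenol
Product: 2 4-(benzyloxy)-2,6-dibromophenol
Conditions: NBS (2.05 equiv), i-Pr2NH (0.1 equiv), CH2Cl2, 0 °C to rt
Reagents that add atoms: N-bromosuccinimide, O=C1CCC(=O)N1Br
Why: Electrophilic aromatic bromination in which the free phenol OH, a stronger director than the benzyl ether and assisted by the amine, sends both bromines to its ortho positions because the para position is blocked.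

**Step 2**
Reactants: 2 4-(benzyloxy)-2,6-dibromophenol
Product: 5 4-(benzyloxy)-2-bromo-6-(trimethylsilyl)phenyl trifluoromethanesulfonate, via aryl trimethylsilyl ether 3 (not isolated), via lithium silylphenoxide 4 (not isolated)
Conditions: (Me3Si)2NH, THF, 70 °C, then evaporation; n-BuLi (1.05 equiv), THF, −78 °C; Tf2O (1.2 equiv), −78 °C to rt
Reagents that add atoms: hexamethyldisilazane, C[Si](C)(C)N[Si](C)(C)C; trifluoromethanesulfonic anhydride, O=S(=O)(OS(=O)(=O)C(F)(F)F)C(F)(F)F
Why: O-Silylation, bromine–lithium exchange at one of the two equivalent bromines and retro-Brook (1,3 O→C) silyl migration give phenoxide 4, whose triflation delivers the 2-silylaryl triflate aryne precursor, the second bromine surviving because only one equivalent of n-BuLi is used at −78 °C.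

**Step 3**
Reactants: 6 methyl 3,4-bis(benzyloxy)benzoate; 7 N,N-dimethylacetamide
Product: 8 3-[3,4-bis(benzyloxy)phenyl]-N,N-dimethyl-3-oxopropanamide
Conditions: LiN(i-Pr)2 (commercial solution, 2.2 equiv), 7 (2.2 equiv), THF, −78 °C; then 6, −78 to 0 °C; aqueous HCl quench
Reagents that add atoms: none
Why: Crossed Claisen condensation in which the lithium enolate of 7 acylates the non-enolisable ester 6, the second equivalent of base deprotonating the β-keto amide so that the equilibrium is driven forward and double addition is prevented.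

**Step 4**
Reactants: 8 3-[3,4-bis(benzyloxy)phenyl]-N,N-dimethyl-3-oxopropanamide
Product: 9 (3S)-3-[3,4-bis(benzyloxy)phenyl]-3-hydroxy-N,N-dimethylpropanamide
Conditions: [RuCl(p-cymene)((R)-BINAP)]Cl (1 mol%), H2 (50 atm), EtOH, 50 °C
Reagents that add atoms: none
Why: Noyori asymmetric hydrogenation of a β-keto amide, in which the substrate chelates ruthenium through both carbonyls and the (R)-BINAP ligand directs hydride to the ketone face that gives the (S)-carbinol (the same spatial sense as (R)-3-hydroxybutanoates, the descriptor changing because aryl outranks CH2CO), the benzyl ethers being inert to the homogeneous catalyst.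

**Step 5**
Reactants: 9 (3S)-3-[3,4-bis(benzyloxy)phenyl]-3-hydroxy-N,N-dimethylpropanamide
Product: 10 (3S)-3-[3,4-bis(benzyloxy)phenyl]-N,N-dimethyl-3-[(trimethylsilyl)oxy]propanamide
Conditions: Me3SiCl (1.3 equiv), imidazole (2 equiv), CH2Cl2, 0 °C; non-aqueous work-up
Reagents that add atoms: chlorotrimethylsilane, C[Si](C)(C)Cl
Why: Silylation of the secondary alcohol turns the proton-bearing OH into a fluoride-cleavable alkoxide precursor so that step 6 runs without a proton source, C3 remaining untouched.

**Step 6**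
Reactants: 10 (3S)-3-[3,4-bis(benzyloxy)phenyl]-N,N-dimethyl-3-[(trimethylsilyl)oxy]propanamide; 5 4-(benzyloxy)-2-bromo-6-(trimethylsilyl)phenyl trifluoromethanesulfonate
Product: 14 (2S)-7-(benzyloxy)-2-[3,4-bis(benzyloxy)phenyl]-5-bromo-2,3-dihydro-4H-chromen-4-one, via cesium alkoxide 11 (not isolated), via aryne 12 (not isolated), via cesium hemiaminal alkoxide 13 (not isolated)
Conditions: CsF (4.5 equiv), 18-crown-6 (0.3 equiv), THF, rt to 40 °C, 5 (1.5 equiv) added slowly; then aqueous NH4Cl
Reagents that add atoms: none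
Why: Proposed new method: fluoride unmasks both partners, cleaving the O–SiMe3 bond of 10 to cesium alkoxide 11 and converting 5 into aryne 12; 11 adds to the aryne carbon remote from bromine (O1–C8a bond), and the aryl anion so formed at C4a attacks the tethered amide carbonyl in a 6-exo-trig closure of ring C (C4a–C4 bond) to give hemiaminal alkoxide 13, which collapses to ketone 14 only on aqueous quench. The closest known reaction type is the aryne annulation of salicylate esters to xanthones (phenoxide addition to the aryne, then intramolecular acyl substitution by the aryl anion), extended here to an aliphatic β-silyloxy carboxamide. No stereocenter is created: C2 comes unchanged from 10 because its C–O bond is never broken, and holding C4 as the base-stable hemiaminal alkoxide 13 until the quench should protect the flavanone from base-induced retro-oxa-Michael racemisation. The step needs regioselective addition to an unsymmetrical aryne, which the bromine next to the aryne secures (inductive stabilisation of the adjacent anion and aryne distortion send the nucleophile to the distal carbon, as in 3-haloarynes), and it needs ring closure to outrun protonation or bromide loss from the aryl anion, which the proton-free medium (silyl ether in place of OH, THF, cesium counter-ion) and the intramolecular six-membered trajectory are meant to secure.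

**Step 7**
Reactants: 14 (2S)-7-(benzyloxy)-2-[3,4-bis(benzyloxy)phenyl]-5-bromo-2,3-dihydro-4H-chromen-4-one
Product: 15 (2S,4S)-7-(benzyloxy)-2-[3,4-bis(benzyloxy)phenyl]-5-bromo-3,4-dihydro-2H-chromen-4-ol
Conditions: NaBH4 (1.5 equiv), THF/MeOH, 0 °C
Reagents that add atoms: none
Why: Borohydride reduction of the aryl ketone, expected to give mainly the 2,4-cis alcohol by axial hydride delivery, the C4 configuration being immaterial because C4 is ionised in step 9 and the aryl bromide and benzyl ethers being inert.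

**Step 8**
Reactants: 16 (−)-epigallocatechin
Product: 17 (2R,3R)-5,7-bis(benzyloxy)-2-[3,4,5-tris(benzyloxy)phenyl]-3,4-dihydro-2H-chromen-3-ol
Conditions: BnBr (5.5 equiv), K2CO3 (6 equiv), DMF, −10 °C to rt, argon
Reagents that add atoms: benzyl bromide, BrCc1ccccc1
Why: Williamson etherification in which carbonate deprotonates only the five phenols and not the secondary 3-OH, low temperature under argon limiting C2 epimerisation and oxidation of the pyrogallol ring so that both stereocenters of 16 are retained.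

**Step 9**
Reactants: 15 (2S,4S)-7-(benzyloxy)-2-[3,4-bis(benzyloxy)phenyl]-5-bromo-3,4-dihydro-2H-chromen-4-ol; 17 (2R,3R)-5,7-bis(benzyloxy)-2-[3,4,5-tris(benzyloxy)phenyl]-3,4-dihydro-2H-chromen-3-ol
Product: 18 (2R,3R)-5,7-bis(benzyloxy)-8-{(2S,4S)-7-(benzyloxy)-2-[3,4-bis(benzyloxy)phenyl]-5-bromo-3,4-dihydro-2H-chromen-4-yl}-2-[3,4,5-tris(benzyloxy)phenyl]-3,4-dihydro-2H-chromen-3-ol (upper unit 2,4-trans)
Conditions: TMSOTf (0.2 equiv), 17 (3 equiv), CH2Cl2, −78 to −20 °C; then Et3N
Reagents that add atoms: none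
Why: Lewis-acid-mediated Friedel–Crafts alkylation (the standard proanthocyanidin coupling) in which TMSOTf ionises the benzylic 4-OH to a flavan-4-yl cation stabilised by O1 and the 7-benzyloxy group, C8 of excess 17 (the more accessible position of its phloroglucinol-type ring A) attacks it, and the new C4 stereocenter is set by substrate control, axial attack anti to the equatorial 2-aryl group giving the 2,4-trans product, which the peri bromine at C5 should further favour by disfavouring an equatorial 4-aryl group.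

**Step 10**
Reactants: 18 the octa-O-benzyl bromo dimer
Product: 19 (2R,3R)-8-[(2S,4R)-2-(3,4-dihydroxyphenyl)-7-hydroxy-3,4-dihydro-2H-chromen-4-yl]-2-(3,4,5-trihydroxyphenyl)-3,4-dihydro-2H-chromene-3,5,7-triol (CNP0211965.1)
Conditions: H2 (1 atm), Pd(OH)2/C, Et3N (2 equiv), THF/MeOH, rt; AcOH added before filtration under argon
Reagents that add atoms: none
Why: Heterogeneous hydrogenolysis removes all eight benzyl ethers and the aryl C–Br bond (hydrodehalogenation, HBr trapped by Et3N to protect the interflavan bond) without touching any stereocenter, the descriptor of the upper C4 changing from S to R only because C4a loses CIP priority when bromine is replaced by hydrogen.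

**Compound list**

1 | 4-(benzyloxy)phenol | Oc1ccc(OCc2ccccc2)cc1 | starting material
2 | 4-(benzyloxy)-2,6-dibromophenol | Oc1c(Br)cc(OCc2ccccc2)cc1Br | intermediate
3 | [4-(benzyloxy)-2,6-dibromophenoxy]trimethylsilane | C[Si](C)(C)Oc1c(Br)cc(OCc2ccccc2)cc1Br | intermediate
4 | lithium 4-(benzyloxy)-2-bromo-6-(trimethylsilyl)phenolate | [Li+].[O-]c1c(Br)cc(OCc2ccccc2)cc1[Si](C)(C)C | intermediate
5 | 4-(benzyloxy)-2-bromo-6-(trimethylsilyl)phenyl trifluoromethanesulfonate | C[Si](C)(C)c1cc(OCc2ccccc2)cc(Br)c1OS(=O)(=O)C(F)(F)F | intermediate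
6 | methyl 3,4-bis(benzyloxy)benzoate | COC(=O)c1ccc(OCc2ccccc2)c(OCc2ccccc2)c1 | starting material
7 | N,N-dimethylacetamide | CC(=O)N(C)C | starting material
8 | 3-[3,4-bis(benzyloxy)phenyl]-N,N-dimethyl-3-oxopropanamide | CN(C)C(=O)CC(=O)c1ccc(OCc2ccccc2)c(OCc2ccccc2)c1 | intermediate
9 | (3S)-3-[3,4-bis(benzyloxy)phenyl]-3-hydroxy-N,N-dimethylpropanamide | CN(C)C(=O)C[C@H](O)c1ccc(OCc2ccccc2)c(OCc2ccccc2)c1 | intermediate
10 | (3S)-3-[3,4-bis(benzyloxy)phenyl]-N,N-dimethyl-3-[(trimethylsilyl)oxy]propanamide | CN(C)C(=O)C[C@H](O[Si](C)(C)C)c1ccc(OCc2ccccc2)c(OCc2ccccc2)c1 | intermediate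
11 | cesium (1S)-1-[3,4-bis(benzyloxy)phenyl]-3-(dimethylamino)-3-oxopropan-1-olate | [Cs+].CN(C)C(=O)C[C@H]([O-])c1ccc(OCc2ccccc2)c(OCc2ccccc2)c1 | intermediate
12 | 5-(benzyloxy)-3-bromo-1,2-didehydrobenzene (5-benzyloxy-3-bromobenzyne) | BrC1=CC(OCc2ccccc2)=CC#C1 | intermediate
13 | cesium (2S)-7-(benzyloxy)-2-[3,4-bis(benzyloxy)phenyl]-5-bromo-4-(dimethylamino)-3,4-dihydro-2H-chromen-4-olate (C4 epimers) | [Cs+].CN(C)C1([O-])C[C@@H](c2ccc(OCc3ccccc3)c(OCc3ccccc3)c2)Oc2cc(OCc3ccccc3)cc(Br)c21 | intermediate
14 | (2S)-7-(benzyloxy)-2-[3,4-bis(benzyloxy)phenyl]-5-bromo-2,3-dihydro-4H-chromen-4-one | O=C1C[C@@H](c2ccc(OCc3ccccc3)c(OCc3ccccc3)c2)Oc2cc(OCc3ccccc3)cc(Br)c21 | intermediate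
15 | (2S,4S)-7-(benzyloxy)-2-[3,4-bis(benzyloxy)phenyl]-5-bromo-3,4-dihydro-2H-chromen-4-ol (2,4-cis) | O[C@H]1C[C@@H](c2ccc(OCc3ccccc3)c(OCc3ccccc3)c2)Oc2cc(OCc3ccccc3)cc(Br)c21 | intermediate
16 | (−)-epigallocatechin, (2R,3R)-2-(3,4,5-trihydroxyphenyl)-3,4-dihydro-2H-chromene-3,5,7-triol | Oc1cc(O)c2c(c1)O[C@H](c1cc(O)c(O)c(O)c1)[C@H](O)C2 | starting material
17 | (2R,3R)-5,7-bis(benzyloxy)-2-[3,4,5-tris(benzyloxy)phenyl]-3,4-dihydro-2H-chromen-3-ol | O(Cc1ccccc1)c1cc(OCc3ccccc3)c2c(c1)O[C@H](c1cc(OCc3ccccc3)c(OCc3ccccc3)c(OCc3ccccc3)c1)[C@H](O)C2 | intermediate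
18 | (2R,3R)-5,7-bis(benzyloxy)-8-{(2S,4S)-7-(benzyloxy)-2-[3,4-bis(benzyloxy)phenyl]-5-bromo-3,4-dihydro-2H-chromen-4-yl}-2-[3,4,5-tris(benzyloxy)phenyl]-3,4-dihydro-2H-chromen-3-ol | O(Cc3ccccc3)c1cc(Br)c2c(c1)O[C@H](c1ccc(OCc3ccccc3)c(OCc3ccccc3)c1)C[C@H]2c1c(OCc3ccccc3)cc(OCc3ccccc3)c2c1O[C@H](c1cc(OCc3ccccc3)c(OCc3ccccc3)c(OCc3ccccc3)c1)[C@H](O)C2 | intermediate
19 | (2R,3R)-8-[(2S,4R)-2-(3,4-dihydroxyphenyl)-7-hydroxy-3,4-dihydro-2H-chromen-4-yl]-2-(3,4,5-trihydroxyphenyl)-3,4-dihydro-2H-chromene-3,5,7-triol | Oc1ccc2c(c1)O[C@H](c1ccc(O)c(O)c1)C[C@H]2c1c(O)cc(O)c2c1O[C@H](c1cc(O)c(O)c(O)c1)[C@H](O)C2 | target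

**Step count.** Total: 10 steps. Longest linear sequence: 7 steps (steps 3, 4, 5, 6, 7, 9, 10).

**Steps most likely to fail**

Step 6. The aryl anion may be protonated before it cyclises, it may lose bromide to form a second aryne, or the C2 configuration may erode under the basic conditions. The fallback sets out from 5 and comes back at 14, and still forms both ring-fusing bonds in one operation by known chemistry. Aryne precursor 5 is heated with purchased (E)-3-[3,4-bis(benzyloxy)phenyl]prop-2-enoic acid F1 and CsF in THF at 125 °C in a sealed tube. This is the known insertion of an aryne into the C–O bond of a carboxylic acid: the carboxylate adds to the aryne and the acyl group shifts from oxygen to carbon. It should give (E)-1-[4-(benzyloxy)-2-bromo-6-hydroxyphenyl]-3-[3,4-bis(benzyloxy)phenyl]prop-2-en-1-one F2. Oxa-Michael cyclisation (NaOAc, EtOH, reflux) should give racemic 7-(benzyloxy)-2-[3,4-bis(benzyloxy)phenyl]-5-bromo-2,3-dihydro-4H-chromen-4-one F3, and preparative chromatography on a chiral stationary phase would deliver 14.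

Step 9. Facial selectivity at C4 may be poor, attack may compete at C6 of the nucleophile, the product may be alkylated a second time, or the cation may eliminate to the flav-3-ene. The fallback sets out from 15 and comes back at 19, replacing the kinetically controlled coupling of protected partners by a reversible, protecting-group-free condensation. Hydrogenolysis of 15 (H2, Pd(OH)2/C, Et3N, THF/MeOH) should give (2S,4S)-2-(3,4-dihydroxyphenyl)-3,4-dihydro-2H-chromene-4,7-diol F4. F4 is then condensed with excess 16 in dilute aqueous-ethanolic HCl at rt, the classical acid condensation of a flavan-4-ol with a flavan-3-ol under thermodynamic control. 19 would be isolated by Sephadex LH-20 and reversed-phase chromatography.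

Step 10. Hydrodebromination may stay incomplete, or the interflavan bond may cleave or the polyphenol oxidise while base and halide are present. The fallback sets out from 18 and comes back at 19, separating the two events. Radical-chain debromination of 18 (Bu3SnH, AIBN, toluene, 80 °C) should give (2R,3R)-5,7-bis(benzyloxy)-8-{(2S,4R)-7-(benzyloxy)-2-[3,4-bis(benzyloxy)phenyl]-3,4-dihydro-2H-chromen-4-yl}-2-[3,4,5-tris(benzyloxy)phenyl]-3,4-dihydro-2H-chromen-3-ol F5. Base-free hydrogenolysis of F5 (H2, Pd(OH)2/C, THF/MeOH/H2O) then gives 19.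

**Further compounds**

F1 | step 6 | (E)-3-[3,4-bis(benzyloxy)phenyl]prop-2-enoic acid (purchased) | OC(=O)/C=C/c1ccc(OCc2ccccc2)c(OCc2ccccc2)c1
F2 | step 6 | (E)-1-[4-(benzyloxy)-2-bromo-6-hydroxyphenyl]-3-[3,4-bis(benzyloxy)phenyl]prop-2-en-1-one | O=C(/C=C/c1ccc(OCc2ccccc2)c(OCc2ccccc2)c1)c1c(O)cc(OCc2ccccc2)cc1Br
F3 | step 6 | racemic 7-(benzyloxy)-2-[3,4-bis(benzyloxy)phenyl]-5-bromo-2,3-dihydro-4H-chromen-4-one | O=C1CC(c2ccc(OCc3ccccc3)c(OCc3ccccc3)c2)Oc2cc(OCc3ccccc3)cc(Br)c21
F4 | step 9 | (2S,4S)-2-(3,4-dihydroxyphenyl)-3,4-dihydro-2H-chromene-4,7-diol | O[C@H]1C[C@@H](c2ccc(O)c(O)c2)Oc2cc(O)ccc21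
F5 | step 10 | (2R,3R)-5,7-bis(benzyloxy)-8-{(2S,4R)-7-(benzyloxy)-2-[3,4-bis(benzyloxy)phenyl]-3,4-dihydro-2H-chromen-4-yl}-2-[3,4,5-tris(benzyloxy)phenyl]-3,4-dihydro-2H-chromen-3-ol | O(Cc3ccccc3)c1ccc2c(c1)O[C@H](c1ccc(OCc3ccccc3)c(OCc3ccccc3)c1)C[C@H]2c1c(OCc3ccccc3)cc(OCc3ccccc3)c2c1O[C@H](c1cc(OCc3ccccc3)c(OCc3ccccc3)c(OCc3ccccc3)c1)[C@H](O)C2
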